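I began with the easy step: I read each hand as a fraction of its own charge.

| flask | left-handed substrate | right-handed substrate | gas | remark | time |
|---|---|---|---|---|---|
| ash | 17 mM | 17 mM | 3.1 mM (held) | run made earlier |  |
| cedar | 26 mM | 26 mM | 3.1 mM (held) | run made earlier |  |
| winter | 12 mM | 12 mM | 3.1 mM (held) |  | 40 min |
| summer | 12 mM | 12 mM | 3.1 mM (held) |  | 150 min |

| run | time / min | right-handed substrate / % | left-handed substrate / % |
|---|---|---|---|
| ash | 2.50 | 47.5 | 45.4 |
| ash | 4.00 | 45.1 | 43.0 |
| ash | 6.00 | 43.8 | 42.1 |
| ash | 10.0 | 41.1 | 37.0 |
| ash | 15.0 | 37.3 | 30.4 |
| ash | 20.0 | 33.3 | 26.8 |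
| ash | 30.0 | 26.1 | 18.7 |
| cedar | 5.00 | 46.5 | 43.4 |
| cedar | 10.0 | 43.1 | 40.5 |
| cedar | 15.0 | 40.7 | 36.3 |
| cedar | 20.0 | 38.1 | 31.7 |
| cedar | 25.0 | 34.5 | 29.6 |
| cedar | 30.0 | 31.5 | 25.7 |

(standard deviation of a reading: 0.5 percentage points)

- partner is single-handed; left-handed substrate and right-handed substrate are mirror images of each other, charged as a racemate, each of them at the stated concentration
- at the start none of the gas is in solution
- an excess is the difference of the two amounts in percent of their sum
- an excess is below zero if the other one leads
- the handed part of partner does not stay in what it makes, so the products of the two hands are mirror images too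

- which one finishes higher in excess of right-handed substrate over left-handed substrate among what is left of the two ("neither" within 2 percentage points) (winter / summer / neither)
- excess of right-handed substrate over left-handed substrate among what is left of the two at the end, winter
- excess of right-handed substrate over left-handed substrate among what is left of the two at the end, summer

At the last ash reading the right-handed substrate stood at 0.522 and the left-handed at 0.374, so less of the left-handed was left. But their gap shifts as a flask runs, so I took the ratio of their logarithms, an apparent selectivity factor 1.51, read off this one ash reading. I assumed that the left-handed fraction stayed the right-handed fraction raised to that power as a flask ran on. So I went round: squaring one fraction squares the other, and the ash excess of 16.5% became 32.2%, then 58.3%. The second round left 20.6% of the charge, near the forecast's 5 mM of 24 mM, so I took 32.2% for winter. Summer runs longer, so I expected 58.3% or more there.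

The forecast differed: winter higher, winter 27% (18% to 36%), summer 1% (−1% to 20%), since with reversible steps “the leftover relaxes towards racemic”.

The flask gave winter 35.3% and summer 69.6%, so summer finished higher.

    partner + left-handed substrate → left-handed product (k = 70.7 M⁻¹ min⁻¹)
    partner + right-handed substrate → right-handed product (k = 37.4 M⁻¹ min⁻¹)
    left-handed substrate ⇌ achiral form (K = 0.0832, k = 0.0313 min⁻¹)
    right-handed substrate ⇌ achiral form (K = 0.0832, k = 0.0313 min⁻¹)
    achiral form → side product (k = 0.0285 min⁻¹)
    2 partner → self-condensation product (k = 3.14 M⁻¹ min⁻¹)
    gas ⇌ partner, rate k7*(csat - [partner]) (kL = 0.239 min⁻¹)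

Summer had reacted >99.9%, and ten times later its excess still stood at 69.6%, so the climb I reckoned stopped there. In winter, the right-handed rest of 22% raised to the factor gives 10.1% for the left-handed, against 11% in the flask.

In the winter flask stopped at 10 min, the right-handed rest of 78% gives by the factor an excess of 6.22%. The computed excess was 7.46%.

The earlier runs and the new flask were computed for substances that don't exist; the scatter is artificial.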